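Everything rests on cutting C5–C10 and C8–C9 (halimane numbering). Because the ring-fusion carbon C10 is sp2 (C1=C10) and lies next to quaternary C9, rings A and B can be read as the adduct of a (5E,7Z)-diene (C5–C8) with the distal C9=C10 π bond of a C1=C10=C9 allene. One nickel-catalysed intramolecular [4+2] cycloaddition should close both rings and set C5, C8 and C9, leaving the other allene π bond as C1=C10. Its substrate is an acyclic methyl ester with the (4S) quaternary centre, the (E,Z)-diene, an (aR) trisubstituted allene and a ketal-masked C11–C13 chain; the epoxy alcohol is built afterwards.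

Key step: step 14

Remark: atoms are numbered as in halimane throughout (C16 is the methyl on C13). The pairing (4S)/(aR)/(5E,7Z) in the cycloaddition substrate corresponds to (4S,5R,8R,9S) in the bicycle, and (13R,14R) in the epoxide.

Assumption: pig liver esterase is taken to give the (R)-half-ester of the alkylated methylmalonate, the sense usual for 2-methylmalonates whose second substituent is a chain of five or more atoms. The antipode would serve equally, because reduction of its acid group instead of its ester group leads to the same hydroxy ester that enters step 5.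

Step 1
Reactants: 1 dimethyl methylmalonate; 2 2-(2-bromoethyl)-1,3-dioxolane
Product: 4 dimethyl 2-[2-(1,3-dioxolan-2-yl)ethyl]-2-methylpropanedioate, via sodium enolate of dimethyl methylmalonate 3 (not isolated)
Conditions: NaH, THF/DMF, 0 °C; then 2, NaI (cat.), 60 °C
Reagents that add atoms: none
Why: Malonate alkylation (SN2), in which the stabilised enolate displaces the primary bromide and builds the still prochiral quaternary C4 with C3–C2–C1 as a masked aldehyde.

Step 2
Reactants: 4 dimethyl 2-[2-(1,3-dioxolan-2-yl)ethyl]-2-methylpropanedioate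
Product: 5 (2R)-2-[2-(1,3-dioxolan-2-yl)ethyl]-3-methoxy-2-methyl-3-oxopropanoic acid
Conditions: pig liver esterase, phosphate buffer pH 7.5/DMSO (9:1), 1 M NaOH (pH-stat), 25 °C; then cold 1 M HCl to pH 3, EtOAc
Reagents that add atoms: water, O
Why: Enzymatic desymmetrisation, in which the esterase distinguishes the two enantiotopic ester groups of a 2-alkyl-2-methylmalonate and hydrolyses one of them, which sets C4 while the acetal survives the neutral buffer.

Step 3
Reactants: 5 (2R)-2-[2-(1,3-dioxolan-2-yl)ethyl]-3-methoxy-2-methyl-3-oxopropanoic acid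
Product: 7 (2S)-2-[2-(1,3-dioxolan-2-yl)ethyl]-3-hydroxy-2-methylpropanoic acid, via lithium salt of the half-ester 6 (not isolated)
Conditions: LiHMDS (1.0 equiv), THF, −20 °C; then LiBH4, 0 → 25 °C; cold 1 M HCl to pH 4
Reagents that add atoms: none
Why: Chemoselective hydride reduction, since LiBH4 reduces the methyl ester while the pre-formed lithium carboxylate is inert, so the acid group (the future C4 ester) is kept and C4 is not touched.

Step 4
Reactants: 7 (2S)-2-[2-(1,3-dioxolan-2-yl)ethyl]-3-hydroxy-2-methylpropanoic acid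
Product: 8 methyl (2S)-2-[2-(1,3-dioxolan-2-yl)ethyl]-3-hydroxy-2-methylpropanoate
Conditions: MeI, KHCO3, DMF, 25 °C
Reagents that add atoms: iodomethane, CI
Why: Carboxylate O-alkylation (SN2 at MeI) under bicarbonate conditions puts the methyl ester on the former acid site and leaves the primary alcohol and the stereocentre alone.

Step 5
Reactants: 8 methyl (2S)-2-[2-(1,3-dioxolan-2-yl)ethyl]-3-hydroxy-2-methylpropanoate
Product: 9 methyl (2S)-2-[2-(1,3-dioxolan-2-yl)ethyl]-2-methyl-3-oxopropanoate
Conditions: Dess–Martin periodinane, pyridine, CH2Cl2, 0 → 25 °C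
Reagents that add atoms: none
Why: Dess–Martin oxidation turns the neopentyl-type primary alcohol into the C5 aldehyde, which cannot epimerise because C4 bears no hydrogen.

Step 6
Reactants: 9 methyl (2S)-2-[2-(1,3-dioxolan-2-yl)ethyl]-2-methyl-3-oxopropanoate
Product: 10 methyl (2S,3E)-2-[2-(1,3-dioxolan-2-yl)ethyl]-4-iodo-2-methylbut-3-enoate
Conditions: CrCl2, CHI3, THF/1,4-dioxane, 0 → 25 °C
Reagents that add atoms: iodoform, IC(I)I
Why: Takai olefination, in which the geminal dichromium reagent adds to the aldehyde and eliminates to the E-vinyl iodide (C5=C6) while ester and acetal are tolerated.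

Step 7
Reactants: 10 methyl (2S,3E)-2-[2-(1,3-dioxolan-2-yl)ethyl]-4-iodo-2-methylbut-3-enoate; 11 (Z)-prop-1-en-1-ylboronic acid
Product: 12 methyl (2S,3E,5Z)-2-[2-(1,3-dioxolan-2-yl)ethyl]-2-methylhepta-3,5-dienoate
Conditions: Pd(PPh3)4 (5 mol %), K3PO4, THF/H2O, 50 °C
Reagents that add atoms: none
Why: Suzuki–Miyaura coupling retains the geometry of both partners, so the E-iodide and the Z-boronic acid give the (5E,7Z)-diene C5–C8.

Step 8
Reactants: 12 methyl (2S,3E,5Z)-2-[2-(1,3-dioxolan-2-yl)ethyl]-2-methylhepta-3,5-dienoate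
Product: 13 methyl (2S,3E,5Z)-2-methyl-2-(3-oxopropyl)hepta-3,5-dienoate
Conditions: 1 M HCl, THF, 25 °C
Reagents that add atoms: water, O
Why: Acid-catalysed acetal hydrolysis frees the C1 aldehyde under conditions mild enough for the diene geometry and the hindered ester.

Step 9
Reactants: 13 methyl (2S,3E,5Z)-2-methyl-2-(3-oxopropyl)hepta-3,5-dienoate; 14 prop-1-yn-1-ylmagnesium bromide
Product: 15 methyl (2S,3E,5Z)-2-(3-hydroxyhex-4-yn-1-yl)-2-methylhepta-3,5-dienoate (both C1 epimers)
Conditions: THF, −78 °C; aq. NH4Cl at −78 °C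
Reagents that add atoms: none
Why: Grignard 1,2-addition of the alkynyl reagent to the aldehyde is far faster at −78 °C than attack on the methyl ester at quaternary C4, and the C1 configuration does not matter because the next step erases it.

Step 10
Reactants: 15 methyl (2S,3E,5Z)-2-(3-hydroxyhex-4-yn-1-yl)-2-methylhepta-3,5-dienoate (both C1 epimers)
Product: 16 methyl (2S,3E,5Z)-2-methyl-2-(3-oxohex-4-yn-1-yl)hepta-3,5-dienoate
Conditions: Dess–Martin periodinane, pyridine, CH2Cl2, 0 °C
Reagents that add atoms: none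
Why: Dess–Martin oxidation of the propargylic alcohol gives the ynone and removes the δ-hydroxy ester before it can lactonise.

Step 11
Reactants: 16 methyl (2S,3E,5Z)-2-methyl-2-(3-oxohex-4-yn-1-yl)hepta-3,5-dienoate
Product: 17 methyl (2S,3E,5Z)-2-[(3S)-3-hydroxyhex-4-yn-1-yl]-2-methylhepta-3,5-dienoate
Conditions: Ru[(S,S)-TsNCHPhCHPhNH](p-cymene) (2 mol %), i-PrOH, 25 °C
Reagents that add atoms: none
Why: Noyori asymmetric transfer hydrogenation, in which the (S,S) ruthenium hydride treats the alkynyl group as it would an aryl group and delivers hydride to one face of the ynone, which should set (1S) under base-free conditions that spare the δ-hydroxy ester.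

Step 12
Reactants: 17 methyl (2S,3E,5Z)-2-[(3S)-3-hydroxyhex-4-yn-1-yl]-2-methylhepta-3,5-dienoate
Product: 18 methyl (2S,3E,5Z)-2-[(3S)-3-(methanesulfonyloxy)hex-4-yn-1-yl]-2-methylhepta-3,5-dienoate
Conditions: MsCl, Et3N, CH2Cl2, −40 °C; used crude
Reagents that add atoms: methanesulfonyl chloride, CS(=O)(=O)Cl
Why: Sulfonylation of the secondary alcohol, with retention at C1, provides the leaving group for the allene synthesis.

Step 13
Reactants: 18 methyl (2S,3E,5Z)-2-[(3S)-3-(methanesulfonyloxy)hex-4-yn-1-yl]-2-methylhepta-3,5-dienoate; 19 2-(2-bromoethyl)-2-methyl-1,3-dioxolane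
Product: 21 methyl (2S,3E,5Z)-2-methyl-2-[(aR)-5-methyl-7-(2-methyl-1,3-dioxolan-2-yl)hepta-3,4-dien-1-yl]hepta-3,5-dienoate, via [2-(2-methyl-1,3-dioxolan-2-yl)ethyl]magnesium bromide 20 (not isolated)
Conditions: 19, Mg, THF, 25 °C; then CuBr·SMe2 (10 mol %), LiBr (20 mol %), −78 °C; then 18, −78 → −40 °C
Reagents that add atoms: none
Why: Copper-catalysed anti-SN2′ substitution, in which the alkylcopper species attacks C9 on the face opposite the departing mesylate, so the (1S) centre becomes the (aR) axis of the C1=C10=C9 allene while ester and diene stay untouched.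

Step 14
Reactants: 21 methyl (2S,3E,5Z)-2-methyl-2-[(aR)-5-methyl-7-(2-methyl-1,3-dioxolan-2-yl)hepta-3,4-dien-1-yl]hepta-3,5-dienoate
Product: 22 methyl (1S,5S,6R,8aR)-1,5,6-trimethyl-5-[2-(2-methyl-1,3-dioxolan-2-yl)ethyl]-1,2,3,5,6,8a-hexahydronaphthalene-1-carboxylate
Conditions: Ni(cod)2 (10 mol %), P(O-2-biphenylyl)3 (30 mol %), THF (0.01 M), 25 → 60 °C
Reagents that add atoms: none
Why: Proposed new method: zerovalent nickel carrying the π-acidic phosphite should bind the s-cis diene and, on the allene face that bears C2, the distal C9=C10 π bond, form C5–C10 by oxidative cyclisation (nickel then held by C9 and the C6–C8 allyl unit) and form C8–C9 by reductive elimination, which amounts to a [4+2] addition that is suprafacial on both partners. The closest known reaction type is the intramolecular [4+2] cycloaddition of a diene to a tethered allene, run thermally or under Ni(cod)2 or [Rh(cod)Cl]2 catalysis, which has not been shown for a fully substituted distal allene carbon joined to a Z diene terminus. Ring B closes as the six-membered cycloaddition ring (C5–C8 plus C9 and C10) and ring A closes through the C5–C10 bond in a fused 6-exo mode across the C2–C3–C4 tether, the untouched allene π bond ending inside ring A as C1=C10. C9 is set by the (aR) axis, because the tether lets the diene reach only the C2 face of C9=C10, whereas C5 and C8 are set by the diene geometry (C4 outside at C5 and methyl inside at C8, hence H5 and the C8 methyl cis) together with the chain-endo arrangement, in which the small C9 methyl and not C11 lies beside the inside methyl and so ends on the face of H5 and the C8 methyl. The step needs the distal and not the proximal π bond to react, which the catalyst and the three-atom tether on the gem-disubstituted C4 (a strain-free six-membered ring A) are relied on to give, and it needs the axis to be transferred without scrambling, which the mild temperature (no [1,5]-hydrogen shift of the Z diene, no allene racemisation) and a reductive elimination faster than allyl isomerisation should secure. C4 is a spectator whose (S) configuration is simply paired with the (aR) axis in the precursor.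

Step 15
Reactants: 22 methyl (1S,5S,6R,8aR)-1,5,6-trimethyl-5-[2-(2-methyl-1,3-dioxolan-2-yl)ethyl]-1,2,3,5,6,8a-hexahydronaphthalene-1-carboxylate
Product: 23 methyl (1S,5S,6R,8aR)-1,5,6-trimethyl-5-[2-(2-methyl-1,3-dioxolan-2-yl)ethyl]-1,2,3,5,6,7,8,8a-octahydronaphthalene-1-carboxylate
Conditions: 2-nitrobenzenesulfonylhydrazide (2-O2NC6H4SO2NHNH2), Et3N, CH2Cl2, 25 °C
Reagents that add atoms: none
Why: Diimide reduction (concerted syn transfer of two hydrogens) is fastest at the cis-disubstituted C6=C7 bond and should leave the trisubstituted C1=C10 bond, with no new stereocentre formed.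

Step 16
Reactants: 23 methyl (1S,5S,6R,8aR)-1,5,6-trimethyl-5-[2-(2-methyl-1,3-dioxolan-2-yl)ethyl]-1,2,3,5,6,7,8,8a-octahydronaphthalene-1-carboxylate
Product: 24 methyl (1S,5S,6R,8aR)-1,5,6-trimethyl-5-(3-oxobutyl)-1,2,3,5,6,7,8,8a-octahydronaphthalene-1-carboxylate
Conditions: AcOH/THF/H2O (3:1:1), 40 °C
Reagents that add atoms: water, O
Why: Mild acidic ketal hydrolysis frees the C13 methyl ketone without moving the C1=C10 double bond.

Step 17
Reactants: 24 methyl (1S,5S,6R,8aR)-1,5,6-trimethyl-5-(3-oxobutyl)-1,2,3,5,6,7,8,8a-octahydronaphthalene-1-carboxylate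
Product: 25 methyl (1S,5S,6R,8aR)-5-[(3E)-5-ethoxy-3-methyl-5-oxopent-3-en-1-yl]-1,5,6-trimethyl-1,2,3,5,6,7,8,8a-octahydronaphthalene-1-carboxylate
Conditions: (EtO)2P(O)CH2CO2Et, NaH, THF, 0 → 65 °C; chromatography
Reagents that add atoms: triethyl phosphonoacetate, CCOC(=O)CP(=O)(OCC)OCC
Why: Horner–Wadsworth–Emmons olefination of the methyl ketone gives mainly the E enoate (ester trans to the larger C12 chain), and the minor Z isomer is removed by chromatography.

Step 18
Reactants: 25 methyl (1S,5S,6R,8aR)-5-[(3E)-5-ethoxy-3-methyl-5-oxopent-3-en-1-yl]-1,5,6-trimethyl-1,2,3,5,6,7,8,8a-octahydronaphthalene-1-carboxylate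
Product: 26 methyl (1S,5S,6R,8aR)-5-[(3E)-5-hydroxy-3-methylpent-3-en-1-yl]-1,5,6-trimethyl-1,2,3,5,6,7,8,8a-octahydronaphthalene-1-carboxylate
Conditions: i-Bu2AlH (2.2 equiv), CH2Cl2, −78 °C; aq. potassium sodium tartrate (KNaC4H4O6)
Reagents that add atoms: none
Why: Hydride 1,2-reduction with i-Bu2AlH at −78 °C takes the unhindered conjugated ethyl ester to the allylic alcohol, whereas the C4 methyl ester on a quaternary carbon beside the ring fusion should react much more slowly.

Step 19
Reactants: 26 methyl (1S,5S,6R,8aR)-5-[(3E)-5-hydroxy-3-methylpent-3-en-1-yl]-1,5,6-trimethyl-1,2,3,5,6,7,8,8a-octahydronaphthalene-1-carboxylate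
Product: 27 methyl (1S,5S,6R,8aR)-5-{2-[(2R,3R)-3-(hydroxymethyl)-2-methyloxiran-2-yl]ethyl}-1,5,6-trimethyl-1,2,3,5,6,7,8,8a-octahydronaphthalene-1-carboxylate
Conditions: Ti(OiPr)4 (10 mol %), D-(−)-diethyl tartrate (12 mol %), t-BuOOH, 4 Å molecular sieves, CH2Cl2, −20 °C
Reagents that add atoms: tert-butyl hydroperoxide, CC(C)(C)OO
Why: Sharpless asymmetric epoxidation, in which the titanium tartrate complex binds the allylic hydroxyl and delivers oxygen under reagent control, D-(−)-diethyl tartrate giving the (13R,14R) epoxide from an E-3-methylalk-2-en-1-ol while the isolated C1=C10 alkene is not touched.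

Compound list
1 | dimethyl methylmalonate | COC(=O)C(C)C(=O)OC | starting material
2 | 2-(2-bromoethyl)-1,3-dioxolane | BrCCC1OCCO1 | starting material
3 | sodium enolate of dimethyl methylmalonate (formed in the flask) | [Na+].COC(=O)C(C)=C([O-])OC | intermediate
4 | dimethyl 2-[2-(1,3-dioxolan-2-yl)ethyl]-2-methylpropanedioate | COC(=O)C(C)(CCC1OCCO1)C(=O)OC | intermediate
5 | (2R)-2-[2-(1,3-dioxolan-2-yl)ethyl]-3-methoxy-2-methyl-3-oxopropanoic acid | OC(=O)[C@@](C)(CCC1OCCO1)C(=O)OC | intermediate
6 | lithium (2R)-2-[2-(1,3-dioxolan-2-yl)ethyl]-3-methoxy-2-methyl-3-oxopropanoate (formed in the flask) | [Li+].[O-]C(=O)[C@@](C)(CCC1OCCO1)C(=O)OC | intermediate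
7 | (2S)-2-[2-(1,3-dioxolan-2-yl)ethyl]-3-hydroxy-2-methylpropanoic acid | OC(=O)[C@@](C)(CCC1OCCO1)CO | intermediate
8 | methyl (2S)-2-[2-(1,3-dioxolan-2-yl)ethyl]-3-hydroxy-2-methylpropanoate | COC(=O)[C@@](C)(CCC1OCCO1)CO | intermediate
9 | methyl (2S)-2-[2-(1,3-dioxolan-2-yl)ethyl]-2-methyl-3-oxopropanoate | COC(=O)[C@@](C)(CCC1OCCO1)C=O | intermediate
10 | methyl (2S,3E)-2-[2-(1,3-dioxolan-2-yl)ethyl]-4-iodo-2-methylbut-3-enoate | COC(=O)[C@@](C)(CCC1OCCO1)/C=C/I | intermediate
11 | (Z)-prop-1-en-1-ylboronic acid | C/C=C\B(O)O | starting material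
12 | methyl (2S,3E,5Z)-2-[2-(1,3-dioxolan-2-yl)ethyl]-2-methylhepta-3,5-dienoate | COC(=O)[C@@](C)(CCC1OCCO1)/C=C/C=C\C | intermediate
13 | methyl (2S,3E,5Z)-2-methyl-2-(3-oxopropyl)hepta-3,5-dienoate | COC(=O)[C@@](C)(CCC=O)/C=C/C=C\C | intermediate
14 | prop-1-yn-1-ylmagnesium bromide (commercial THF solution) | CC#C[Mg]Br | starting material
15 | methyl (2S,3E,5Z)-2-(3-hydroxyhex-4-yn-1-yl)-2-methylhepta-3,5-dienoate (both C1 epimers) | COC(=O)[C@@](C)(CCC(O)C#CC)/C=C/C=C\C | intermediate
16 | methyl (2S,3E,5Z)-2-methyl-2-(3-oxohex-4-yn-1-yl)hepta-3,5-dienoate | COC(=O)[C@@](C)(CCC(=O)C#CC)/C=C/C=C\C | intermediate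
17 | methyl (2S,3E,5Z)-2-[(3S)-3-hydroxyhex-4-yn-1-yl]-2-methylhepta-3,5-dienoate | COC(=O)[C@@](C)(CC[C@H](O)C#CC)/C=C/C=C\C | intermediate
18 | methyl (2S,3E,5Z)-2-[(3S)-3-(methanesulfonyloxy)hex-4-yn-1-yl]-2-methylhepta-3,5-dienoate | COC(=O)[C@@](C)(CC[C@H](OS(C)(=O)=O)C#CC)/C=C/C=C\C | intermediate
19 | 2-(2-bromoethyl)-2-methyl-1,3-dioxolane | CC1(CCBr)OCCO1 | starting material
20 | [2-(2-methyl-1,3-dioxolan-2-yl)ethyl]magnesium bromide (formed in the flask) | CC1(CC[Mg]Br)OCCO1 | intermediate
21 | methyl (2S,3E,5Z)-2-methyl-2-[(aR)-5-methyl-7-(2-methyl-1,3-dioxolan-2-yl)hepta-3,4-dien-1-yl]hepta-3,5-dienoate (cycloaddition substrate) | COC(=O)[C@@](C)(CCC([H])=[C@]=C(C)CCC1(C)OCCO1)/C=C/C=C\C | intermediate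
22 | methyl (1S,5S,6R,8aR)-1,5,6-trimethyl-5-[2-(2-methyl-1,3-dioxolan-2-yl)ethyl]-1,2,3,5,6,8a-hexahydronaphthalene-1-carboxylate (cycloadduct; halimane C1=C10 and C6=C7) | COC(=O)[C@@]1(C)CCC=C2[C@H]1C=C[C@@H](C)[C@]2(C)CCC1(C)OCCO1 | intermediate
23 | methyl (1S,5S,6R,8aR)-1,5,6-trimethyl-5-[2-(2-methyl-1,3-dioxolan-2-yl)ethyl]-1,2,3,5,6,7,8,8a-octahydronaphthalene-1-carboxylate | COC(=O)[C@@]1(C)CCC=C2[C@H]1CC[C@@H](C)[C@]2(C)CCC1(C)OCCO1 | intermediate
24 | methyl (1S,5S,6R,8aR)-1,5,6-trimethyl-5-(3-oxobutyl)-1,2,3,5,6,7,8,8a-octahydronaphthalene-1-carboxylate | COC(=O)[C@@]1(C)CCC=C2[C@H]1CC[C@@H](C)[C@]2(C)CCC(C)=O | intermediate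
25 | methyl (1S,5S,6R,8aR)-5-[(3E)-5-ethoxy-3-methyl-5-oxopent-3-en-1-yl]-1,5,6-trimethyl-1,2,3,5,6,7,8,8a-octahydronaphthalene-1-carboxylate | COC(=O)[C@@]1(C)CCC=C2[C@H]1CC[C@@H](C)[C@]2(C)CC/C(C)=C/C(=O)OCC | intermediate
26 | methyl (1S,5S,6R,8aR)-5-[(3E)-5-hydroxy-3-methylpent-3-en-1-yl]-1,5,6-trimethyl-1,2,3,5,6,7,8,8a-octahydronaphthalene-1-carboxylate | COC(=O)[C@@]1(C)CCC=C2[C@H]1CC[C@@H](C)[C@]2(C)CC/C(C)=C/CO | intermediate
27 | methyl (1S,5S,6R,8aR)-5-{2-[(2R,3R)-3-(hydroxymethyl)-2-methyloxiran-2-yl]ethyl}-1,5,6-trimethyl-1,2,3,5,6,7,8,8a-octahydronaphthalene-1-carboxylate (CNP0324371.2) | COC(=O)[C@@]1(C)CCC=C2[C@H]1CC[C@@H](C)[C@]2(C)CC[C@@]1(C)O[C@@H]1CO | target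

Total step count: 19 steps.
Longest linear sequence: 19 steps (from 1 and 2 to 27); 11, 14 and 19 are purchased reagents.

Steps most likely to fail

Step 14 (the step labelled as a proposed new method). The diene may add to the proximal C1=C10 π bond and close a five-membered ring, the hindered C9 may not be engaged at all, or allyl-nickel isomerisation may scramble the stereochemistry. The fallback uses known chemistry, sets out from ynone 16 and returns at 22. A thermal intramolecular Diels–Alder reaction of 16 (degassed toluene, 110–140 °C, sealed vessel) uses the ketone-activated C9≡C10 alkyne as dienophile, forms the same C5–C10 and C8–C9 bonds and should give the bicyclic cross-conjugated dienone F1, with H5 and the C8 methyl cis through suprafacial addition to the (E,Z)-diene. Conjugate addition of the cuprate made from Grignard reagent 20 and CuBr·SMe2 (THF, −40 °C) to C9, anti to the neighbouring C8 methyl, gives the bromomagnesium enolate F2, which is trapped in the same flask with PhNTf2 as the enol triflate F3. Palladium-catalysed formate reduction of the triflate (Pd(OAc)2, PPh3, Bu3N, HCO2H, DMF, 60 °C) then gives 22. The price is weaker control of the C4/C5 relationship, which rests only on the conformational preference of the tether, so diastereomers may have to be separated at F1, and F1 must be kept from air to avoid aromatisation.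

Step 2. The enzymatic hydrolysis may be poorly selective between the two ester groups or may run in the opposite sense. The fallback sets out from diester 4 and returns at 5. Half-saponification of 4 (KOH, 1 equiv, MeOH, 25 °C) gives the racemic half-ester F4. It is resolved by crystallisation of its salt with 1-phenylethylamine, the diastereomeric salt F5; the amine is used as the enantiomer whose salt with the (R)-acid proves the less soluble one. Acidification returns 5. The (S)-acid from the mother liquor is not lost, since reduction of its acid group (i-BuOCOCl, N-methylmorpholine, then NaBH4) leads to the same hydroxy ester 8.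

Step 13. Copper-induced racemisation may erode the allene axis, and direct SN2 attack or reduction may compete with the anti-SN2′ path when a functionalised primary alkyl group is transferred. The fallback sets out from aldehyde 13 and returns at 21; it exchanges the roles so that copper delivers the methyl group. 2-(But-3-yn-1-yl)-2-methyl-1,3-dioxolane F6 (from commercial hex-5-yn-2-one, ethylene glycol and TsOH) is deprotonated (n-BuLi, THF, −78 °C) to the lithium acetylide F7 and added to 13 to give the propargylic alcohol F8 as a C1 epimer mixture. Dess–Martin oxidation gives the ynone F9. Transfer hydrogenation with the enantiomeric catalyst Ru[(R,R)-TsNCHPhCHPhNH](p-cymene) in i-PrOH gives the (1R) alcohol F10, and mesylation gives F11. MeMgBr with CuBr·SMe2 and LiBr (THF, −78 °C) then adds methyl to C9 anti to the mesylate and should give the same (aR) allene 21.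

Further compounds
F1 | step 14 | methyl (1S,6R,8aR)-1,5,6-trimethyl-4-oxo-1,2,3,4,6,8a-hexahydronaphthalene-1-carboxylate | COC(=O)[C@@]1(C)CCC(=O)C=2[C@H]1C=C[C@@H](C)C=2C
F2 | step 14 | bromomagnesium enolate of the C9 conjugate adduct (C1–O–MgBr, C1=C10) | COC(=O)[C@@]1(C)CCC(O[Mg]Br)=C2[C@H]1C=C[C@@H](C)[C@]2(C)CCC1(C)OCCO1
F3 | step 14 | methyl (1S,5S,6R,8aR)-1,5,6-trimethyl-5-[2-(2-methyl-1,3-dioxolan-2-yl)ethyl]-4-(trifluoromethanesulfonyloxy)-1,2,3,5,6,8a-hexahydronaphthalene-1-carboxylate | COC(=O)[C@@]1(C)CCC(OS(=O)(=O)C(F)(F)F)=C2[C@H]1C=C[C@@H](C)[C@]2(C)CCC1(C)OCCO1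
F4 | step 2 | racemic 2-[2-(1,3-dioxolan-2-yl)ethyl]-3-methoxy-2-methyl-3-oxopropanoic acid | OC(=O)C(C)(CCC1OCCO1)C(=O)OC
F5 | step 2 | 1-phenylethylammonium (2R)-2-[2-(1,3-dioxolan-2-yl)ethyl]-3-methoxy-2-methyl-3-oxopropanoate (one amine enantiomer, its stereocentre left unspecified in the SMILES) | CC([NH3+])c1ccccc1.[O-]C(=O)[C@@](C)(CCC1OCCO1)C(=O)OC
F6 | step 13 | 2-(but-3-yn-1-yl)-2-methyl-1,3-dioxolane | C#CCCC1(C)OCCO1
F7 | step 13 | lithium acetylide of 2-(but-3-yn-1-yl)-2-methyl-1,3-dioxolane | [Li]C#CCCC1(C)OCCO1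
F8 | step 13 | methyl (2S,3E,5Z)-2-[3-hydroxy-7-(2-methyl-1,3-dioxolan-2-yl)hept-4-yn-1-yl]-2-methylhepta-3,5-dienoate (both C1 epimers) | COC(=O)[C@@](C)(CCC(O)C#CCCC1(C)OCCO1)/C=C/C=C\C
F9 | step 13 | methyl (2S,3E,5Z)-2-methyl-2-[7-(2-methyl-1,3-dioxolan-2-yl)-3-oxohept-4-yn-1-yl]hepta-3,5-dienoate | COC(=O)[C@@](C)(CCC(=O)C#CCCC1(C)OCCO1)/C=C/C=C\C
F10 | step 13 | methyl (2S,3E,5Z)-2-[(3R)-3-hydroxy-7-(2-methyl-1,3-dioxolan-2-yl)hept-4-yn-1-yl]-2-methylhepta-3,5-dienoate | COC(=O)[C@@](C)(CC[C@@H](O)C#CCCC1(C)OCCO1)/C=C/C=C\C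
F11 | step 13 | methyl (2S,3E,5Z)-2-[(3R)-3-(methanesulfonyloxy)-7-(2-methyl-1,3-dioxolan-2-yl)hept-4-yn-1-yl]-2-methylhepta-3,5-dienoate | COC(=O)[C@@](C)(CC[C@@H](OS(C)(=O)=O)C#CCCC1(C)OCCO1)/C=C/C=C\C
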